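Product cannot be what the substrate turns into at once: in the dusk run at 50.0 min, substrate is down to 8% of the charge and product is at 20%, so 72.0% of the charge stands in neither peak.

| setting | dusk | summer | flask |
|---|---|---|---|
| substrate | 2.1 M | 1.5 M | 1.5 M |
| coupling partner | 1.5 M (fed, over 40 min) | 2.2 M (fed, over 40 min) | 1.50 M (fed, over 40 min) |
| remark | run made earlier; the fed solution adds 1.0 times the starting volume | run made earlier; the fed solution adds 1.0 times the starting volume | the fed solution adds 1.0 times the starting volume |
| time |  |  | 1.5 h |

| run | time / min | product / % | substrate / % |
|---|---|---|---|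
| dusk | 20.0 | 5 | 31 |
| dusk | 40.0 | 12 | 18 |
| dusk | 50.0 | 20 | 8 |
| dusk | 80.0 | 33 | 5 |
| dusk | 90.0 | 42 | 5 |
| summer | 20.0 | 4 | 32 |
| summer | 40.0 | 13 | 17 |
| summer | 50.0 | 21 | 9 |
| summer | 80.0 | 32 | 9 |
| summer | 90.0 | 42 | 6 |

(standard deviation of a reading: 2 percentage points)

- charges are per starting volume, the dose included; the dosed solution carries all of it

1. amount of product in percent of the substrate charged, at 10 min, 30 min and 1.5 h

Does the fate of a molecule depend on its neighbours? The summer run holds twice the partner per substrate of the dusk run, yet at 90.0 min their product readings are 42% and 42%. Read within the scatter, the fraction of the charge follows the clock and not the charge, as first-order steps do. This flask has a partner-to-substrate ratio of 1.00, between the 0.714 of the dusk run and the 1.47 of the summer run, so it should follow the same curve.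

What, then, is the chance of one charged molecule? The arrival chance, the fraction of the charge standing as product at 90.0 min, reads 42.0% as the mean of the two runs. That is the reckoning here for 1.5 h.

How does that chance build up? The mean product is 4.50% at 20.0 min and 12.5% at 40.0 min, so doubling the clock multiplies it by 2.78. Carried along that power curve, the reckoning gives 1.62% at 10 min and 8.18% at 30 min.

The forecast, holding that “the percent course looks independent of both concentrations”, gives 2%, 9.5% and 42%, higher than this reckoning at the two early times.

The flask gives 0.798%, 8.09% and 40.2%.

    substrate ⇌ dormant form (K = 0.480, k = 4.10 × 10⁻⁴ /s)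
    intermediate C → intermediate D (k = 9.60 × 10⁻⁴ /s)
    substrate → intermediate A (k = 6.60 × 10⁻⁴ /s)
    substrate → intermediate C (k = 6.10 × 10⁻⁵ /s)
    intermediate A → intermediate B (k = 3.70 × 10⁻⁴ /s)
    intermediate B ⇌ intermediate D (K = 2.30, k = 0.00100 /s)
    intermediate D ⇌ product (K = 3.20, k = 0.0130 /s)

This flask ended 1.8 percentage points below the arrival chance, less than the 2 points of one reading. By the end of the feed at 0.667 h, substrate had fallen to 16.7%, while intermediate A stood at 37.6%, the dormant form at 12.7% and product at 13.5%. By 1.50 h, intermediate A had dropped to 22.4%, its net passing into intermediate B had reached 60.9% of the charge, and product stood at 40.2%. A second flask has twice the substrate and all other amounts as they are: the arrival chance is 42.0%, and its product stands at 40.2%.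

(The numbers in the tables were computed from invented constants, and the scatter is random.)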